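The readings stem from a simulated flask with constants of no real substance, noise included.

I decided to choose the option by counting turnovers: how many lifetimes of each process fit into the wait, as read from the two runs.

| setting | Thursday's | Tuesday's | flask |
|---|---|---|---|
| substrate | 21 mM | 14 mM | 21 mM |
| remark | the very flask that is asked about, followed so far | run made earlier |  |
| time |  |  | 8.0 d |

- green: at 8.0 d take out 90 % of the target then present, then wait 8.0 d
- grey: at 8.0 d add substrate, 50.0 % of the amount charged, then wait 8.0 d
- red: change nothing and wait 8.0 d more

- removed target is counted in
- additions bring no volume worth counting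

- target, in percent of the substrate first charged, at 8.0 d
- the option that brings most further target ("none" if no option brings more than 2 percentage points) (green / grey / red / none)
- target present, with what was taken out counted in, in percent of the substrate first charged, after green
- target present, with what was taken out counted in, in percent of the substrate first charged, after red

Thursday's run (percent of the substrate charged)

| time / d | target / % |
|---|---|
| 0.333 | 18.7 |
| 1.04 | 15.5 |
| 1.67 | 16.2 |
| 3.00 | 14.1 |
| 4.00 | 15.3 |
| 5.00 | 13.5 |
| 6.00 | 12.5 |

Tuesday's run (percent of the substrate charged)

| time / h | target / % |
|---|---|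
| 1.00 | 35.8 |
| 3.00 | 24.7 |
| 5.00 | 19.8 |
| 8.00 | 15.9 |
| 12.0 | 16.0 |
| 15.0 | 15.3 |
| 20.0 | 18.0 |

(readings scatter by 1 percentage point)

I read the tables against each other. Tuesday's flask started at [substrate] = 14 mM and Thursday's at 21 mM, yet Tuesday's target read 16.0 % at 12.0 h and Thursday's read 15.5 % at 1.04 d. So I took the percentages as independent of the charge, which is first-order behaviour.

Tuesday's first rows stood above that level by 20 percentage points, then 8.7 points, which gave a fast lifetime of 2.43 h. Thursday's rows, from 15.5 % down to 12.5 % at 6.00 d, gave a sag constant of 0.0434 /d.

The wait of 8.0 d therefore held 78.9 fast turnovers but a sag count, the sag constant times the wait, of 0.347. Because the first far exceeds the second, I treated the fast exchange as a finished pre-equilibrium after any disturbance, with target back at its share of the pool, near 16.0 %, and the sag multiplying by exp(−count).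

For Thursday's flask I reckoned 11.5 % at 8.0 d. Red then gave 8.10 %, grey 13.8 % and green, with the removed target counted in, 17.3 %, so green came out ahead in my reckoning.

The forecast said “The reservoir refills the target” and gave 12.1 % now, 18 % after green and 8.6 % after red, choosing green as I did. My figures ran lower than its figures.

Thursday's flask gave 11.8 % at 8.0 d, and green was best, reaching 18.8 % against 9.41 % after red.

    substrate ⇌ target (K = 1.30, k = 0.0280 /min)
    target ⇌ isomer of the product A (K = 2.60, k = 2.20 × 10⁻⁴ /min)
    isomer of the product A ⇌ isomer of the product B (K = 2.10, k = 0.00370 /min)
    substrate ⇌ dormant form (K = 5.30, k = 0.0160 /min)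

At 8.00 d that flask held more dormant form than target, 48.7 % against 11.8 %. The sag count took 11.8 % to 8.33 % after the wait, where the flask stood at 9.41 %. Run backwards over 5.00 d, the same sag constant gave 14.7 % for the neighbouring reading at 3.0 d, which stood at 14.4 %.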